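## Analysis of the target

Target 41 consists of a cyclopentane, a 5-hydroxy-2-methoxy-3-methylphenyl ring and two chains. Two neighbouring ring carbons of the cyclopentane are quaternary. C-a carries a methyl group and a CH2–C(=O) arm that runs on through a CH2 group and an E-trisubstituted alkene to the benzylic CH2 of the arene. C-b carries a methyl group and the carbonyl of an E-enone that ends in a tertiary allylic alcohol. C-a and C-b are the only stereocentres (both R), with the two methyl groups, and so the two carbonyl arms, cis; as neither bears hydrogen, nothing can be corrected by epimerisation once the C-a–C-b bond exists. The sensitive groups are the β,γ-unsaturated ketone (its doubly activated CH2 lets the alkene move into conjugation), the γ-hydroxy enone (a Michael acceptor whose tertiary allylic alcohol ionises in acid) and the electron-rich phenol (easily oxidised to a quinone). The difficulty is to build two adjacent, fully substituted carbons as one enantiomer while keeping their two carbonyl arms different. The strategy rests on the C-a–C-b bond: C-a is β to the chain ketone and C-b is α to the enone carbonyl, so the ketone carbon, its CH2, C-a, C-b and the enone carbonyl carbon form a 1,5-dicarbonyl array. This is the retron of a Michael addition inside a five-membered ring, so the ring is closed by adding the α-carbon of a methyl ketone (future C-b) to the β-carbon of a tethered enoate (future C-a), with a removable chiral amine setting both centres.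

## Retrosynthetic reasoning

**41 from 40.** The phenol and the tertiary alcohol are carried as silyl ethers to the end, because the fragment coupling uses a carbanion and the free phenol is oxidation-prone. One buffered fluoride step removes both.

**40 from 36 and 26 (through 38 and 39).** The bond between the chain ketone carbon and the CH2 that lies between ketone and alkene is cut. This divides the molecule into two halves of similar size, an allylic sulfone 36 carrying the arene and an aldehyde 26 carrying the ring. The sulfonyl group makes the allylic carbanion react at the carbon next to sulfur, so the position and E geometry of the alkene are kept. Its later reductive removal passes through a dienolate that is protonated at the α-carbon, which gives the β,γ-unsaturated ketone directly. The forward steps have to add the carbanion to the aldehyde of 26 in the presence of its enone, oxidise the carbinol (39) and cleave the C–S bond.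

**26 from 14 and 18 (through 21, 23 and 24).** The enone C=C is cut by an aldol condensation. The methyl ketone of 14 has only one enolisable side and aldehyde 18 cannot enolise, so the condensation is unambiguous. The ester arm is then brought to the aldehyde level by full reduction to diol 24 and double re-oxidation, which is more dependable than a partial ester reduction next to an enone.

**14 from 9 and 10.** The C-a–C-b bond is cut. It is the only ring bond that is α to one carbonyl and β to another, and cutting it opens the ring to the acyclic keto enoate 9. The single stereocentre of 9 is enolisable and is erased in the reaction, so the whole stereochemical problem is placed in one step, and the two arms emerge already differentiated as acetyl and acetate. The forward reaction has to join two fully substituted carbons in a 5-exo closure, with the arms cis and in one absolute sense, under control of amine 10.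

**9 from 3 and 4 (through 7); 3 from 1.** The bond between C6 and C7 of 9 is made by alkylating the acetoacetate 4 with chloride 3, after which the tert-butyl ester is removed under acid, so no enolate of 9 is ever formed. The E-enoate 3 comes from alkyne 1 by methylalumination and acylation, which fixes the alkene geometry by mechanism.

**36 from 31 and 32 (through 33, 34 and 35); 31 from 27 (through 28, 29 and 30).** The trisubstituted E-alkene is made by cross-metathesis of the allyl arene 31 with methacrolein 32, followed by reduction, bromination and sulfinate displacement. The allyl group is placed by an aromatic Claisen rearrangement, which can only reach the one free position next to the oxygen that later becomes the methyl ether. Differentiation of the two hydroxyl groups of 27 relies on the methyl group next to one of them.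

**18 from 15 (through 16).** The protected α-hydroxy aldehyde comes from silylation and ozonolysis of the tertiary allylic alcohol 15.

## Alternatives that were turned down

**Alternative 1:** De Mayo photocycloaddition and retro-aldol.
- Disconnection: the C-a–CH2 bond of the arm and the C-b–acyl bond are cut together. This leads to 1,2-dimethylcyclopentene A2 and the enantiopure acetoacetate equivalent 2-tert-butyl-6-methyl-1,3-dioxin-4-one A1 of the required handedness.
- Forward key step: irradiation near 300 nm would join the two alkenes in a [2+2] cycloaddition to the cis-anti-cis photoadduct A3. Acetal cleavage and retro-aldol opening of the cyclobutane would then give keto acid A4, the acid of 14.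
- For it: both quaternary carbons come from a tetrasubstituted alkene in one step, excited-state cycloadditions are little slowed by substitution, the cis relation is fixed by the ring fusion, and the symmetric alkene raises no regiochemical question. On the certainty of making the two quaternary centres it is stronger than the chosen strategy.
- Against it: the absolute configuration depends on how well a tert-butyl group on the acetal carbon, remote from the reacting carbons, differentiates the two faces of a nearly flat dioxinone towards a hindered alkene. A1 needs several steps from an enantiopure hydroxy acid, A2 is volatile, and preparative photochemistry of an enone chromophore is hard to scale and to drive to completion.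
- Comparison: the chosen strategy offers thermal chemistry, a cheap controller that sits directly on the reacting enamine and is sold as both enantiomers, and access to 14 in four steps from catalogue chemicals. It pays for this with less certainty in the bond formation.

**Alternative 2:** Meso cyclobutene opened by enantioselective cross-metathesis.
- Disconnection: both arms are traced back to the two alkene carbons of the meso cyclobutene cis-1,5-dimethylbicyclo[3.2.0]hept-6-ene A5.
- Forward key step: ring-opening cross-metathesis of A5 with butyl vinyl ether A6 on an enantiopure alkylidene of hexavalent molybdenum, Mo(N-2,6-iPr2C6H3)(CHCMe2Ph)(NC4H4)(OAr*) with a binaphthol-derived aryloxide OAr*. It would give A7, with a Z-enol ether on C-a and a vinyl group on C-b.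
- For it: the quaternary centres and their cis relation exist before the asymmetric step, which only has to tell two enantiotopic alkene carbons apart. Ring strain drives the opening, and the enol ether is a masked CH2–CHO arm at the oxidation level of 26. On these points it is as strong as or stronger than the chosen strategy.
- Against it: the alkene of A5 is flanked by two quaternary carbons, so the metallacyclobutane must form beside a neopentyl centre on either side, which is slow and unproven for enantiodiscrimination. A5 needs its own multistep synthesis, the catalyst is air-sensitive and not a catalogue reagent, and the vinyl group on C-b must still be oxidised to the methyl ketone before the same aldol work begins.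
- Comparison: the chosen strategy delivers acetyl and ester arms directly from an acyclic precursor made in three steps and needs no specialised catalyst. The alternative would in return avoid forming a hindered C–C bond.

**Alternative 3:** Asymmetric Pauson–Khand enone, cuprate methylation, enol ether cleavage.
- Disconnection: the C-a–C-b bond is cut together with the two bonds to a one-carbon carbonyl bridge, which leads to 2-methylhept-1-en-6-yne A8.
- Forward key step: an intramolecular Pauson–Khand reaction on a cationic monovalent rhodium catalyst from [Rh(CO)2Cl]2, AgOTf and enantiopure BINAP would give (R)-5-methylbicyclo[3.3.0]oct-1-en-3-one A9 and set C-a. Conjugate addition of a methyl cuprate would create C-b, cis by the ring fusion, and cleavage of the trapped enol ether would open the second ring into the two arms.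
- For it: every step has close precedent, the asymmetric step is catalytic and the cis relation is enforced. On precedent it is stronger than the chosen strategy, and for that reason it serves below as the fallback for the key step.
- Against it: an enyne with a 1,1-disubstituted alkene, a terminal alkyne and an unsubstituted tether is the least favourable class for this cyclocarbonylation. The methylated ketone is meso, so chirality survives only in the regiodefined enol ether, which must never equilibrate. The cleavage leaves a formyl group on C-b and an acid on C-a, so the enone has to be built by acetylide addition and redox steps, which makes the route longer.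
- Comparison: the chosen strategy reaches both arms at useful oxidation levels in one step from an acyclic precursor, and stores the chirality in two quaternary carbons that cannot be lost.

Key step: step 4

**Assumptions (remarks on the chemistry).**
- The ring closure is taken to run through the E-enamine 12, the arrangement that is fixed in the ring enamines of the known intermolecular cases. On that basis the S-amine 10 leads to (1R,2R)-14; if the sense proved opposite, the R-amine would take its place.
- tert-Butyl 2-methyl-3-oxobutanoate 4 is taken as a catalogue chemical (otherwise one methylation of tert-butyl acetoacetate).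
- Compounds 21, 24 and 38 are carried as mixtures at centres that are removed later.

## Route

**Step 1**
Reactants: 1 5-chloropent-1-yne
Product: 3 methyl (2E)-6-chloro-3-methylhex-2-enoate, via alkenylalane 2 (not isolated)
Conditions: AlMe3 (2 equiv), Cp2ZrCl2 (0.25 equiv), CH2Cl2, 0 °C → rt; then ClCO2Me, 0 °C → rt; aq. HCl work-up
Reagents that add atoms: trimethylaluminium, C[Al](C)C; methyl chloroformate, COC(=O)Cl
Why: Zirconium-catalysed methylalumination (Negishi carboalumination) adds methyl and aluminium syn across the terminal alkyne with aluminium at the terminus, and the alkenylalane is acylated with retention, so only the E-enoate should form; the primary chloride is inert.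

**Step 2**
Reactants: 4 tert-butyl 2-methyl-3-oxobutanoate; 3 methyl (2E)-6-chloro-3-methylhex-2-enoate
Product: 7 1-tert-butyl 8-methyl (6E)-2-acetyl-2,6-dimethyloct-6-enedioate, via sodium enolate 5 (not isolated), via iodide 6 (not isolated)
Conditions: NaH, DMF, 0 °C; then 3, NaI (0.2 equiv), 60 °C
Reagents that add atoms: none
Why: C-alkylation of a β-keto ester enolate by a primary iodide formed in the flask (Finkelstein exchange); the enolate is too weak a base to touch the γ-hydrogens of the enoate, and the new quaternary carbon is racemic, which does not matter.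

**Step 3**
Reactants: 7 1-tert-butyl 8-methyl (6E)-2-acetyl-2,6-dimethyloct-6-enedioate
Product: 9 methyl (2E)-3,7-dimethyl-8-oxonon-2-enoate, via keto acid 8 (not isolated)
Conditions: CF3CO2H, CH2Cl2, 0 °C → rt; evaporate; toluene, 90 °C
Reagents that add atoms: none
Why: Acidolysis of the tert-butyl ester and thermal decarboxylation of the β-keto acid through its enol leave the methyl enoate untouched; no ketone enolate is formed, so no racemic Michael closure can precede the key step.

**Step 4**
Reactants: 9 methyl (2E)-3,7-dimethyl-8-oxonon-2-enoate; 10 (S)-1-phenylethylamine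
Product: 14 methyl 2-[(1R,2R)-2-acetyl-1,2-dimethylcyclopentyl]acetate, via imine 11 (not isolated), via enamine 12 (not isolated), via cyclised imine 13 (not isolated)
Conditions: 10 (1.2 equiv), TsOH·H2O (2 mol%), toluene, reflux, Dean–Stark trap; then 110–130 °C, sealed vessel, Ar; then AcOH/H2O/THF, rt
Reagents that add atoms: water, O
Why: Proposed new method: condensation of 9 with 10 gives imine 11, which equilibrates with the more substituted secondary enamine 12 (this erases the racemic centre of 9); the enamine carbon then adds to the enoate β-carbon while the N–H hydrogen passes to the enoate α-carbon through a six-membered, aza-ene-like transition state, giving imine 13, which aqueous acetic acid hydrolyses to 14 with return of the amine. The closest known reaction type is the Michael alkylation of 1-phenylethylamine imines of α-substituted ketones with electron-poor alkenes, which builds single quaternary centres on unhindered acceptors, also in ring-forming variants with less substituted enoates; joining two quaternary carbons on a β,β-disubstituted enoate has not been shown. The cyclopentane closes in the 5-exo-trig mode allowed by the three-carbon tether, whereas the less substituted enamine could only close a seven-membered ring, so the regiochemistry is secured by the substrate. C-b (C2 of 14) is controlled by the amine stereocentre: with N–H syn to the enamine double bond and the benzylic C–H eclipsing the N–C bond, the phenyl group covers one face and the enoate adds to the other. C-a (C1 of 14) is controlled by the internal proton transfer, which holds the enoate CH next to the carbon bearing nitrogen and so places the two carbonyl arms cis. Reaction through the E-enamine drawn for 12 (tether cis to the enamine methyl carbon, ester turned away from the amine substituent) leads from the S-amine to the (1R,2R) product. The step needs enamine regioselectivity, one enamine face and the cis relation; heating is kept as short as conversion allows, because the nitrogen could otherwise attack the ester.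

**Step 5**
Reactants: 15 2-methylbut-3-en-2-ol
Product: 16 triethyl[(2-methylbut-3-en-2-yl)oxy]silane
Conditions: Et3SiOTf, 2,6-lutidine, CH2Cl2, −78 → 0 °C
Reagents that add atoms: triethylsilyl trifluoromethanesulfonate, CC[Si](CC)(CC)OS(=O)(=O)C(F)(F)F
Why: Silylation of a tertiary alcohol needs the silyl triflate; the triethylsilyl ether is robust enough for the steps ahead and is removed by fluoride together with the aryl silyl ether.

**Step 6**
Reactants: 16 triethyl[(2-methylbut-3-en-2-yl)oxy]silane
Product: 18 2-methyl-2-[(triethylsilyl)oxy]propanal, via ozonide 17 (not isolated)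
Conditions: O3, CH2Cl2, −78 °C; then PPh3, −78 °C → rt
Reagents that add atoms: ozone, O=[O+][O-]
Why: Ozonolysis of the terminal alkene with reductive work-up gives the aldehyde, which has no α-hydrogen and so cannot enolise or self-condense.

**Step 7**
Reactants: 14 methyl 2-[(1R,2R)-2-acetyl-1,2-dimethylcyclopentyl]acetate; 18 2-methyl-2-[(triethylsilyl)oxy]propanal
Product: 21 methyl 2-[(1R,2R)-2-{3-hydroxy-4-methyl-4-[(triethylsilyl)oxy]pentanoyl}-1,2-dimethylcyclopentyl]acetate, via boron enolate 19 (not isolated), via boron aldolate 20 (not isolated)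
Conditions: Bu2BOTf, iPr2NEt, CH2Cl2, −78 °C; then 18, −78 → 0 °C; then H2O2, MeOH, pH 7 buffer, 0 °C
Reagents that add atoms: none
Why: Boron-mediated aldol addition: soft enolisation can only take place at the methyl group (the other α-carbon is quaternary, the ester is not enolised), and a boron enolate does not attack the cis-disposed ester, which a lithium enolate might do in a Dieckmann-type closure. The new carbinol centre is not controlled and is removed in step 8.

**Step 8**
Reactants: 21 methyl 2-[(1R,2R)-2-{3-hydroxy-4-methyl-4-[(triethylsilyl)oxy]pentanoyl}-1,2-dimethylcyclopentyl]acetate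
Product: 23 methyl 2-[(1R,2R)-1,2-dimethyl-2-{(2E)-4-methyl-4-[(triethylsilyl)oxy]pent-2-enoyl}cyclopentyl]acetate, via mesylate 22 (not isolated)
Conditions: MsCl, Et3N, CH2Cl2, 0 °C; then DBU, 0 °C → rt
Reagents that add atoms: none
Why: Mesylation followed by E1cB elimination should give the conjugated enone as the E isomer, the bulky silyloxy-bearing carbon turning away from the acyl group.

**Step 9**
Reactants: 23 methyl 2-[(1R,2R)-1,2-dimethyl-2-{(2E)-4-methyl-4-[(triethylsilyl)oxy]pent-2-enoyl}cyclopentyl]acetate
Product: 24 2-[(1R,2R)-2-{(2E)-1-hydroxy-4-methyl-4-[(triethylsilyl)oxy]pent-2-en-1-yl}-1,2-dimethylcyclopentyl]ethan-1-ol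
Conditions: iBu2AlH (5 equiv), CH2Cl2, −78 → 0 °C; aq. KNaC4H4O6 (potassium sodium tartrate) work-up
Reagents that add atoms: none
Why: iBu2AlH reduces the ester to the primary alcohol and the enone by 1,2-addition to the allylic alcohol; the new carbinol centre is uncontrolled and is oxidised away in step 10, and the silyl ether and alkene are inert.

**Step 10**
Reactants: 24 2-[(1R,2R)-2-{(2E)-1-hydroxy-4-methyl-4-[(triethylsilyl)oxy]pent-2-en-1-yl}-1,2-dimethylcyclopentyl]ethan-1-ol
Product: 26 2-[(1R,2R)-1,2-dimethyl-2-{(2E)-4-methyl-4-[(triethylsilyl)oxy]pent-2-enoyl}cyclopentyl]acetaldehyde, via alkoxysulfonium salt 25 (not isolated)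
Conditions: (COCl)2, DMSO, CH2Cl2, −78 °C; then Et3N, −78 → 0 °C
Reagents that add atoms: none
Why: Swern oxidation converts both hydroxyl groups to alkoxysulfonium ions before base is added, so no hydroxy aldehyde exists that could close to a lactol and be oxidised to a lactone; the aldehyde and the enone appear together.

**Step 11**
Reactants: 27 2-methylhydroquinone
Product: 28 2-methyl-4-[(triisopropylsilyl)oxy]phenol
Conditions: iPr3SiCl (1.0 equiv), imidazole, DMF, 0 °C
Reagents that add atoms: chlorotriisopropylsilane, CC(C)[Si](Cl)(C(C)C)C(C)C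
Why: The bulky silyl chloride should react preferentially at the hydroxyl group without an ortho substituent; the regioisomer and any bis-silyl ether are removed by chromatography.

**Step 12**
Reactants: 28 2-methyl-4-[(triisopropylsilyl)oxy]phenol
Product: 29 triisopropyl[3-methyl-4-(prop-2-en-1-yloxy)phenoxy]silane
Conditions: allyl bromide, K2CO3, acetone, reflux
Reagents that add atoms: allyl bromide, C=CCBr
Why: Williamson ether synthesis on the remaining phenol; the aryl triisopropylsilyl ether withstands carbonate in acetone.

**Step 13**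
Reactants: 29 triisopropyl[3-methyl-4-(prop-2-en-1-yloxy)phenoxy]silane
Product: 30 2-methyl-6-(prop-2-en-1-yl)-4-[(triisopropylsilyl)oxy]phenol
Conditions: N,N-diethylaniline, 190 °C
Reagents that add atoms: none
Why: Aromatic Claisen rearrangement: the [3,3] shift can only end at the one free ortho position, since the other carries the methyl group and the para position the silyloxy group; tautomerisation restores the phenol.

**Step 14**
Reactants: 30 2-methyl-6-(prop-2-en-1-yl)-4-[(triisopropylsilyl)oxy]phenol
Product: 31 triisopropyl[4-methoxy-3-methyl-5-(prop-2-en-1-yl)phenoxy]silane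
Conditions: MeI, K2CO3, DMF, rt
Reagents that add atoms: iodomethane, CI
Why: O-Methylation of the doubly flanked phenoxide with the small electrophile; all other positions are blocked.

**Step 15**
Reactants: 31 triisopropyl[4-methoxy-3-methyl-5-(prop-2-en-1-yl)phenoxy]silane; 32 methacrolein
Product: 33 (2E)-4-{2-methoxy-3-methyl-5-[(triisopropylsilyl)oxy]phenyl}-2-methylbut-2-enal
Conditions: 32 (5 equiv), second-generation Grubbs catalyst RuCl2(=CHPh)(H2IMes)(PCy3) (5 mol%), CH2Cl2, 40 °C
Reagents that add atoms: none
Why: Olefin cross-metathesis of a terminal alkene with an excess of the 1,1-disubstituted enal; the trisubstituted enal should form under thermodynamic control as the E isomer, with ethene lost.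

**Step 16**
Reactants: 33 (2E)-4-{2-methoxy-3-methyl-5-[(triisopropylsilyl)oxy]phenyl}-2-methylbut-2-enal
Product: 34 (2E)-4-{2-methoxy-3-methyl-5-[(triisopropylsilyl)oxy]phenyl}-2-methylbut-2-en-1-ol
Conditions: NaBH4, CeCl3·7H2O, MeOH, 0 °C
Reagents that add atoms: none
Why: Luche reduction gives clean 1,2-reduction of the enal without touching the alkene geometry.

**Step 17**
Reactants: 34 (2E)-4-{2-methoxy-3-methyl-5-[(triisopropylsilyl)oxy]phenyl}-2-methylbut-2-en-1-ol
Product: 35 {3-[(2E)-4-bromo-3-methylbut-2-en-1-yl]-4-methoxy-5-methylphenoxy}triisopropylsilane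
Conditions: CBr4, PPh3, CH2Cl2, 0 °C
Reagents that add atoms: tetrabromomethane, BrC(Br)(Br)Br
Why: Appel bromination of a primary allylic alcohol proceeds by direct displacement under neutral conditions, so neither allylic transposition nor loss of the E geometry is expected.

**Step 18**
Reactants: 35 {3-[(2E)-4-bromo-3-methylbut-2-en-1-yl]-4-methoxy-5-methylphenoxy}triisopropylsilane
Product: 36 {3-[(2E)-4-(benzenesulfonyl)-3-methylbut-2-en-1-yl]-4-methoxy-5-methylphenoxy}triisopropylsilane
Conditions: PhSO2Na, DMF, rt
Reagents that add atoms: sodium benzenesulfinate, [Na+].[O-]S(=O)c1ccccc1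
Why: Sulfinate displaces the primary allylic bromide through sulfur (SN2), giving the allylic sulfone with the alkene unchanged.

**Step 19**
Reactants: 36 {3-[(2E)-4-(benzenesulfonyl)-3-methylbut-2-en-1-yl]-4-methoxy-5-methylphenoxy}triisopropylsilane; 26 2-[(1R,2R)-1,2-dimethyl-2-{(2E)-4-methyl-4-[(triethylsilyl)oxy]pent-2-enoyl}cyclopentyl]acetaldehyde
Product: 38 (2E)-1-[(1R,2R)-2-[(4E)-3-(benzenesulfonyl)-2-hydroxy-6-{2-methoxy-3-methyl-5-[(triisopropylsilyl)oxy]phenyl}-4-methylhex-4-en-1-yl]-1,2-dimethylcyclopentyl]-4-methyl-4-[(triethylsilyl)oxy]pent-2-en-1-one, via lithiated sulfone 37 (not isolated)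
Conditions: nBuLi, THF, −78 °C; then 26, −78 °C; AcOH quench at −78 °C
Reagents that add atoms: none
Why: Addition of an α-lithiated allylic sulfone to an aldehyde (first stage of a Julia-type coupling): the carbanion reacts at the carbon next to sulfur, and the aldehyde is far more electrophilic than the enone, whose carbonyl and β-carbon are both flanked by quaternary carbons. The two new stereocentres are uncontrolled and are removed in steps 20 and 21.

**Step 20**
Reactants: 38 (2E)-1-[(1R,2R)-2-[(4E)-3-(benzenesulfonyl)-2-hydroxy-6-{2-methoxy-3-methyl-5-[(triisopropylsilyl)oxy]phenyl}-4-methylhex-4-en-1-yl]-1,2-dimethylcyclopentyl]-4-methyl-4-[(triethylsilyl)oxy]pent-2-en-1-one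
Product: 39 (2E)-1-[(1R,2R)-2-[(4E)-3-(benzenesulfonyl)-6-{2-methoxy-3-methyl-5-[(triisopropylsilyl)oxy]phenyl}-4-methyl-2-oxohex-4-en-1-yl]-1,2-dimethylcyclopentyl]-4-methyl-4-[(triethylsilyl)oxy]pent-2-en-1-one
Conditions: Dess–Martin periodinane, NaHCO3, CH2Cl2, 0 °C → rt
Reagents that add atoms: none
Why: Dess–Martin oxidation of the secondary alcohol under nearly neutral conditions spares the silyl ethers, the alkenes and the protected arene, and avoids the base that could move the alkene of the acidic keto sulfone.

**Step 21**
Reactants: 39 (2E)-1-[(1R,2R)-2-[(4E)-3-(benzenesulfonyl)-6-{2-methoxy-3-methyl-5-[(triisopropylsilyl)oxy]phenyl}-4-methyl-2-oxohex-4-en-1-yl]-1,2-dimethylcyclopentyl]-4-methyl-4-[(triethylsilyl)oxy]pent-2-en-1-one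
Product: 40 (2E)-1-[(1R,2R)-2-[(4E)-6-{2-methoxy-3-methyl-5-[(triisopropylsilyl)oxy]phenyl}-4-methyl-2-oxohex-4-en-1-yl]-1,2-dimethylcyclopentyl]-4-methyl-4-[(triethylsilyl)oxy]pent-2-en-1-one
Conditions: SmI2 (2.5 equiv), THF/MeOH, −78 °C
Reagents that add atoms: none
Why: Reductive desulfonylation of an α-sulfonyl ketone by divalent samarium: electron transfer expels sulfinate and leaves a samarium dienolate, which methanol protonates at the α-carbon, so the β,γ-unsaturated ketone forms with the E-alkene in place. At −78 °C and without additives the hindered enone should be reduced much more slowly than the keto sulfone.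

**Step 22**
Reactants: 40 (2E)-1-[(1R,2R)-2-[(4E)-6-{2-methoxy-3-methyl-5-[(triisopropylsilyl)oxy]phenyl}-4-methyl-2-oxohex-4-en-1-yl]-1,2-dimethylcyclopentyl]-4-methyl-4-[(triethylsilyl)oxy]pent-2-en-1-one
Product: 41 (2E)-4-hydroxy-1-[(1R,2R)-2-[(4E)-6-(5-hydroxy-2-methoxy-3-methylphenyl)-4-methyl-2-oxohex-4-en-1-yl]-1,2-dimethylcyclopentyl]-4-methylpent-2-en-1-one
Conditions: Bu4NF, AcOH (1:1), THF, 0 °C → rt
Reagents that add atoms: none
Why: Fluoride cleaves the aryl silyl ether and the tertiary triethylsilyl ether in one operation; buffering with acetic acid keeps the medium from enolising the β,γ-unsaturated ketone.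

## Compound list

1 | 5-chloropent-1-yne | C#CCCCCl | starting material
2 | [(1E)-5-chloro-2-methylpent-1-en-1-yl]dimethylalane | C[Al](C)/C=C(\C)CCCCl | intermediate (not isolated)
3 | methyl (2E)-6-chloro-3-methylhex-2-enoate | COC(=O)/C=C(\C)CCCCl | intermediate
4 | tert-butyl 2-methyl-3-oxobutanoate | CC(=O)C(C)C(=O)OC(C)(C)C | starting material
5 | sodium enolate of tert-butyl 2-methyl-3-oxobutanoate | CC([O-])=C(C)C(=O)OC(C)(C)C.[Na+] | intermediate (not isolated)
6 | methyl (2E)-6-iodo-3-methylhex-2-enoate | COC(=O)/C=C(\C)CCCI | intermediate (not isolated)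
7 | 1-tert-butyl 8-methyl (6E)-2-acetyl-2,6-dimethyloct-6-enedioate (racemic) | COC(=O)/C=C(\C)CCCC(C)(C(C)=O)C(=O)OC(C)(C)C | intermediate
8 | (6E)-2-acetyl-8-methoxy-2,6-dimethyl-8-oxooct-6-enoic acid (racemic) | COC(=O)/C=C(\C)CCCC(C)(C(C)=O)C(O)=O | intermediate (not isolated)
9 | methyl (2E)-3,7-dimethyl-8-oxonon-2-enoate (racemic) | CC(=O)C(C)CCC/C(C)=C/C(=O)OC | intermediate
10 | (S)-1-phenylethylamine | C[C@H](N)c1ccccc1 | starting material
11 | methyl (2E)-3,7-dimethyl-8-{[(1S)-1-phenylethyl]imino}non-2-enoate | CC(=N[C@@H](C)c1ccccc1)C(C)CCC/C(C)=C/C(=O)OC | intermediate (not isolated)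
12 | methyl (2E,7E)-3,7-dimethyl-8-{[(1S)-1-phenylethyl]amino}nona-2,7-dienoate | C/C(N[C@@H](C)c1ccccc1)=C(/C)CCC/C(C)=C/C(=O)OC | intermediate (not isolated)
13 | methyl 2-[(1R,2R)-1,2-dimethyl-2-{1-[(1S)-1-phenylethylimino]ethyl}cyclopentyl]acetate | COC(=O)C[C@@]1(C)CCC[C@@]1(C)C(C)=N[C@@H](C)c1ccccc1 | intermediate (not isolated)
14 | methyl 2-[(1R,2R)-2-acetyl-1,2-dimethylcyclopentyl]acetate | COC(=O)C[C@@]1(C)CCC[C@@]1(C)C(C)=O | intermediate
15 | 2-methylbut-3-en-2-ol | CC(C)(O)C=C | starting material
16 | triethyl[(2-methylbut-3-en-2-yl)oxy]silane | CC[Si](CC)(CC)OC(C)(C)C=C | intermediate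
17 | 3-{2-[(triethylsilyl)oxy]propan-2-yl}-1,2,4-trioxolane | CC[Si](CC)(CC)OC(C)(C)C1OCOO1 | intermediate (not isolated)
18 | 2-methyl-2-[(triethylsilyl)oxy]propanal | CC[Si](CC)(CC)OC(C)(C)C=O | intermediate
19 | methyl 2-[(1R,2R)-2-{1-[(dibutylboranyl)oxy]ethenyl}-1,2-dimethylcyclopentyl]acetate | COC(=O)C[C@@]1(C)CCC[C@@]1(C)C(=C)OB(CCCC)CCCC | intermediate (not isolated)
20 | methyl 2-[(1R,2R)-2-{3-[(dibutylboranyl)oxy]-4-methyl-4-[(triethylsilyl)oxy]pentanoyl}-1,2-dimethylcyclopentyl]acetate | COC(=O)C[C@@]1(C)CCC[C@@]1(C)C(=O)CC(OB(CCCC)CCCC)C(C)(C)O[Si](CC)(CC)CC | intermediate (not isolated)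
21 | methyl 2-[(1R,2R)-2-{3-hydroxy-4-methyl-4-[(triethylsilyl)oxy]pentanoyl}-1,2-dimethylcyclopentyl]acetate (carbinol epimers) | COC(=O)C[C@@]1(C)CCC[C@@]1(C)C(=O)CC(O)C(C)(C)O[Si](CC)(CC)CC | intermediate
22 | methyl 2-[(1R,2R)-2-{3-[(methanesulfonyl)oxy]-4-methyl-4-[(triethylsilyl)oxy]pentanoyl}-1,2-dimethylcyclopentyl]acetate | COC(=O)C[C@@]1(C)CCC[C@@]1(C)C(=O)CC(OS(C)(=O)=O)C(C)(C)O[Si](CC)(CC)CC | intermediate (not isolated)
23 | methyl 2-[(1R,2R)-1,2-dimethyl-2-{(2E)-4-methyl-4-[(triethylsilyl)oxy]pent-2-enoyl}cyclopentyl]acetate | COC(=O)C[C@@]1(C)CCC[C@@]1(C)C(=O)/C=C/C(C)(C)O[Si](CC)(CC)CC | intermediate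
24 | 2-[(1R,2R)-2-{(2E)-1-hydroxy-4-methyl-4-[(triethylsilyl)oxy]pent-2-en-1-yl}-1,2-dimethylcyclopentyl]ethan-1-ol (carbinol epimers) | OCC[C@@]1(C)CCC[C@@]1(C)C(O)/C=C/C(C)(C)O[Si](CC)(CC)CC | intermediate
25 | bis(alkoxydimethylsulfonium) dichloride of diol 24 | C[S+](C)OCC[C@@]1(C)CCC[C@@]1(C)C(O[S+](C)C)/C=C/C(C)(C)O[Si](CC)(CC)CC.[Cl-].[Cl-] | intermediate (not isolated)
26 | 2-[(1R,2R)-1,2-dimethyl-2-{(2E)-4-methyl-4-[(triethylsilyl)oxy]pent-2-enoyl}cyclopentyl]acetaldehyde | O=CC[C@@]1(C)CCC[C@@]1(C)C(=O)/C=C/C(C)(C)O[Si](CC)(CC)CC | intermediate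
27 | 2-methylhydroquinone (2-methylbenzene-1,4-diol) | Cc1cc(O)ccc1O | starting material
28 | 2-methyl-4-[(triisopropylsilyl)oxy]phenol | Cc1cc(O[Si](C(C)C)(C(C)C)C(C)C)ccc1O | intermediate
29 | triisopropyl[3-methyl-4-(prop-2-en-1-yloxy)phenoxy]silane | C=CCOc1ccc(O[Si](C(C)C)(C(C)C)C(C)C)cc1C | intermediate
30 | 2-methyl-6-(prop-2-en-1-yl)-4-[(triisopropylsilyl)oxy]phenol | C=CCc1cc(O[Si](C(C)C)(C(C)C)C(C)C)cc(C)c1O | intermediate
31 | triisopropyl[4-methoxy-3-methyl-5-(prop-2-en-1-yl)phenoxy]silane | C=CCc1cc(O[Si](C(C)C)(C(C)C)C(C)C)cc(C)c1OC | intermediate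
32 | methacrolein (2-methylprop-2-enal) | CC(=C)C=O | starting material
33 | (2E)-4-{2-methoxy-3-methyl-5-[(triisopropylsilyl)oxy]phenyl}-2-methylbut-2-enal | O=C/C(C)=C/Cc1cc(O[Si](C(C)C)(C(C)C)C(C)C)cc(C)c1OC | intermediate
34 | (2E)-4-{2-methoxy-3-methyl-5-[(triisopropylsilyl)oxy]phenyl}-2-methylbut-2-en-1-ol | OC/C(C)=C/Cc1cc(O[Si](C(C)C)(C(C)C)C(C)C)cc(C)c1OC | intermediate
35 | {3-[(2E)-4-bromo-3-methylbut-2-en-1-yl]-4-methoxy-5-methylphenoxy}triisopropylsilane | BrC/C(C)=C/Cc1cc(O[Si](C(C)C)(C(C)C)C(C)C)cc(C)c1OC | intermediate
36 | {3-[(2E)-4-(benzenesulfonyl)-3-methylbut-2-en-1-yl]-4-methoxy-5-methylphenoxy}triisopropylsilane | O=S(=O)(C/C(C)=C/Cc1cc(O[Si](C(C)C)(C(C)C)C(C)C)cc(C)c1OC)c1ccccc1 | intermediate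
37 | α-lithio derivative of sulfone 36 | [Li]C(/C(C)=C/Cc1cc(O[Si](C(C)C)(C(C)C)C(C)C)cc(C)c1OC)S(=O)(=O)c1ccccc1 | intermediate (not isolated)
38 | (2E)-1-[(1R,2R)-2-[(4E)-3-(benzenesulfonyl)-2-hydroxy-6-{2-methoxy-3-methyl-5-[(triisopropylsilyl)oxy]phenyl}-4-methylhex-4-en-1-yl]-1,2-dimethylcyclopentyl]-4-methyl-4-[(triethylsilyl)oxy]pent-2-en-1-one (diastereomer mixture in the chain) | COc1c(C)cc(O[Si](C(C)C)(C(C)C)C(C)C)cc1C/C=C(\C)C(S(=O)(=O)c1ccccc1)C(O)C[C@@]1(C)CCC[C@@]1(C)C(=O)/C=C/C(C)(C)O[Si](CC)(CC)CC | intermediate
39 | (2E)-1-[(1R,2R)-2-[(4E)-3-(benzenesulfonyl)-6-{2-methoxy-3-methyl-5-[(triisopropylsilyl)oxy]phenyl}-4-methyl-2-oxohex-4-en-1-yl]-1,2-dimethylcyclopentyl]-4-methyl-4-[(triethylsilyl)oxy]pent-2-en-1-one | COc1c(C)cc(O[Si](C(C)C)(C(C)C)C(C)C)cc1C/C=C(\C)C(S(=O)(=O)c1ccccc1)C(=O)C[C@@]1(C)CCC[C@@]1(C)C(=O)/C=C/C(C)(C)O[Si](CC)(CC)CC | intermediate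
40 | (2E)-1-[(1R,2R)-2-[(4E)-6-{2-methoxy-3-methyl-5-[(triisopropylsilyl)oxy]phenyl}-4-methyl-2-oxohex-4-en-1-yl]-1,2-dimethylcyclopentyl]-4-methyl-4-[(triethylsilyl)oxy]pent-2-en-1-one | COc1c(C)cc(O[Si](C(C)C)(C(C)C)C(C)C)cc1C/C=C(\C)CC(=O)C[C@@]1(C)CCC[C@@]1(C)C(=O)/C=C/C(C)(C)O[Si](CC)(CC)CC | intermediate
41 | (2E)-4-hydroxy-1-[(1R,2R)-2-[(4E)-6-(5-hydroxy-2-methoxy-3-methylphenyl)-4-methyl-2-oxohex-4-en-1-yl]-1,2-dimethylcyclopentyl]-4-methylpent-2-en-1-one | COc1c(C)cc(O)cc1C/C=C(\C)CC(=O)C[C@@]1(C)CCC[C@@]1(C)C(=O)/C=C/C(C)(C)O | target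

## Step count and least certain steps

Total step count: 22. Longest linear sequence: 12 steps (steps 1–4, 7–10 and 19–22 from 1; the arene branch, steps 11–18 and 19–22 from 27, is equally long).

**Step 4 (key step, Proposed new method).**
- What may go wrong: the C–C bond may not form, because two fully substituted carbons must be joined at a β,β-disubstituted enoate and the addition can revert. Prolonged heating may let the nitrogen attack the ester and close a lactam. Reaction through the other enamine geometry would lower or invert the enantioselectivity; inversion alone is answered by using the R-amine.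
- Fallback (known chemistry, sets out from 1 and returns at 24): the chloride of 1 would be exchanged with NaI in acetone to give 5-iodopent-1-yne F1. Coupling with isopropenylmagnesium bromide (2.2 equiv, Li2CuCl4 cat., THF) would give 2-methylhept-1-en-6-yne F2. A Pauson–Khand reaction of F2 under CO with the cationic monovalent rhodium catalyst from [Rh(CO)2Cl]2, AgOTf and the appropriate BINAP enantiomer would give (5R)-5-methylbicyclo[3.3.0]oct-1-en-3-one F3 (identical with A9), which fixes C-a. Me2CuLi with Me3SiCl would add the second methyl group to the ring-fusion carbon, cis by necessity, and trap the enolate as cis-1,5-dimethyl-3-(trimethylsilyloxy)bicyclo[3.3.0]oct-2-ene F4; the regiodefined enol ether keeps the chirality that the meso ketone would lose. Ozonolysis (O3, then PPh3) would give 2-[(1R,2R)-2-formyl-1,2-dimethylcyclopentyl]acetic acid F5, and Me3SiCHN2 its ester, methyl 2-[(1R,2R)-2-formyl-1,2-dimethylcyclopentyl]acetate F6. Triethyl[(2-methylbut-3-yn-2-yl)oxy]silane F7 (from 2-methylbut-3-yn-2-ol and Et3SiCl) would be deprotonated with nBuLi to its lithium acetylide F8 and added to the aldehyde of F6 to give methyl 2-[(1R,2R)-2-{1-hydroxy-4-methyl-4-[(triethylsilyl)oxy]pent-2-yn-1-yl}-1,2-dimethylcyclopentyl]acetate F9. NaAlH2(OCH2CH2OMe)2 would then reduce the propargylic alcohol to the E-allylic alcohol and the ester to the primary alcohol, which is diol 24.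

**Step 19.**
- What may go wrong: the sulfonyl carbanion may add to the enone (at the carbonyl or in conjugate fashion) or remove an α-hydrogen of the aldehyde instead of adding to it, and the adduct may revert on warming. The carbanion is basic, and the enone, though hindered, is present in the same molecule.
- Fallback (sets out from 23 and returns at 40): Luche reduction of 23 (NaBH4, CeCl3·7H2O, MeOH) would give methyl 2-[(1R,2R)-2-{(2E)-1-hydroxy-4-methyl-4-[(triethylsilyl)oxy]pent-2-en-1-yl}-1,2-dimethylcyclopentyl]acetate F10. With a trace of TsOH this would close to the lactone (4aR,7aR)-4a,7a-dimethyl-1-{(1E)-3-methyl-3-[(triethylsilyl)oxy]but-1-en-1-yl}hexahydrocyclopenta[c]pyran-3(1H)-one F11. Acylation of 37 (2.2 equiv) by F11 would give the keto sulfone with a free allylic alcohol, (4E)-3-(benzenesulfonyl)-1-[(1R,2R)-2-{(2E)-1-hydroxy-4-methyl-4-[(triethylsilyl)oxy]pent-2-en-1-yl}-1,2-dimethylcyclopentyl]-6-{2-methoxy-3-methyl-5-[(triisopropylsilyl)oxy]phenyl}-4-methylhex-4-en-2-one F12, with no enone or aldehyde present. SmI2 in THF/MeOH would remove the sulfonyl group to give the hydroxy ketone F13, the 3-desulfonyl analogue of F12, and MnO2 would oxidise the allylic alcohol to the enone of 40.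

**Step 21.**
- What may go wrong: electron transfer to the γ-silyloxy enone may compete with C–S cleavage, with loss of the silyloxy group or saturation of the enone, and the alkene may move into conjugation when the dienolate is protonated.
- Fallback (sets out from 34 and returns at 40, no sulfone and no reductant): 34 would be converted with MsCl, LiCl and 2,4,6-collidine in DMF into {3-[(2E)-4-chloro-3-methylbut-2-en-1-yl]-4-methoxy-5-methylphenoxy}triisopropylsilane F14. Activated zerovalent barium (from BaI2 and lithium biphenylide, THF, −78 °C) would turn F14 into the allylbarium chloride F15, a reagent class that adds to aldehydes at its α-carbon with retention of alkene geometry. Addition of F15 to 26 would give the homoallylic alcohol (2E)-1-[(1R,2R)-2-[(4E)-2-hydroxy-6-{2-methoxy-3-methyl-5-[(triisopropylsilyl)oxy]phenyl}-4-methylhex-4-en-1-yl]-1,2-dimethylcyclopentyl]-4-methyl-4-[(triethylsilyl)oxy]pent-2-en-1-one F16, and Dess–Martin oxidation of F16 would give 40.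

**Step 22.**
- What may go wrong: fluoride may act as a base and shift the β,γ-double bond into conjugation with the ketone, and the hindered tertiary silyl ether may be cleaved only slowly.
- Fallback (sets out from 39 and returns at 41): the order of the last two steps would be exchanged. Both silyl groups would be removed from 39 with HF·pyridine in THF/pyridine to give (2E)-1-[(1R,2R)-2-[(4E)-3-(benzenesulfonyl)-6-(5-hydroxy-2-methoxy-3-methylphenyl)-4-methyl-2-oxohex-4-en-1-yl]-1,2-dimethylcyclopentyl]-4-hydroxy-4-methylpent-2-en-1-one F17. SmI2 in THF/MeOH at −78 °C would then remove the sulfonyl group as the last step, so the β,γ-unsaturated ketone never meets fluoride.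

## Further compounds

F1 | step 4 | 5-iodopent-1-yne | C#CCCCI
F2 | step 4 | 2-methylhept-1-en-6-yne | C#CCCCC(C)=C
F3 | step 4 | (5R)-5-methylbicyclo[3.3.0]oct-1-en-3-one | O=C1C[C@@]2(C)CCCC2=C1
F4 | step 4 | cis-1,5-dimethyl-3-(trimethylsilyloxy)bicyclo[3.3.0]oct-2-ene (single enantiomer) | C[Si](C)(C)OC1=C[C@]2(C)CCC[C@]2(C)C1
F5 | step 4 | 2-[(1R,2R)-2-formyl-1,2-dimethylcyclopentyl]acetic acid | OC(=O)C[C@@]1(C)CCC[C@@]1(C)C=O
F6 | step 4 | methyl 2-[(1R,2R)-2-formyl-1,2-dimethylcyclopentyl]acetate | COC(=O)C[C@@]1(C)CCC[C@@]1(C)C=O
F7 | step 4 | triethyl[(2-methylbut-3-yn-2-yl)oxy]silane | CC[Si](CC)(CC)OC(C)(C)C#C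
F8 | step 4 | lithium acetylide of triethyl[(2-methylbut-3-yn-2-yl)oxy]silane | [Li]C#CC(C)(C)O[Si](CC)(CC)CC
F9 | step 4 | methyl 2-[(1R,2R)-2-{1-hydroxy-4-methyl-4-[(triethylsilyl)oxy]pent-2-yn-1-yl}-1,2-dimethylcyclopentyl]acetate | COC(=O)C[C@@]1(C)CCC[C@@]1(C)C(O)C#CC(C)(C)O[Si](CC)(CC)CC
F10 | step 19 | methyl 2-[(1R,2R)-2-{(2E)-1-hydroxy-4-methyl-4-[(triethylsilyl)oxy]pent-2-en-1-yl}-1,2-dimethylcyclopentyl]acetate | COC(=O)C[C@@]1(C)CCC[C@@]1(C)C(O)/C=C/C(C)(C)O[Si](CC)(CC)CC
F11 | step 19 | (4aR,7aR)-4a,7a-dimethyl-1-{(1E)-3-methyl-3-[(triethylsilyl)oxy]but-1-en-1-yl}hexahydrocyclopenta[c]pyran-3(1H)-one | O=C1C[C@@]2(C)CCC[C@@]2(C)C(/C=C/C(C)(C)O[Si](CC)(CC)CC)O1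
F12 | step 19 | (4E)-3-(benzenesulfonyl)-1-[(1R,2R)-2-{(2E)-1-hydroxy-4-methyl-4-[(triethylsilyl)oxy]pent-2-en-1-yl}-1,2-dimethylcyclopentyl]-6-{2-methoxy-3-methyl-5-[(triisopropylsilyl)oxy]phenyl}-4-methylhex-4-en-2-one | COc1c(C)cc(O[Si](C(C)C)(C(C)C)C(C)C)cc1C/C=C(\C)C(S(=O)(=O)c1ccccc1)C(=O)C[C@@]1(C)CCC[C@@]1(C)C(O)/C=C/C(C)(C)O[Si](CC)(CC)CC
F13 | step 19 | (4E)-1-[(1R,2R)-2-{(2E)-1-hydroxy-4-methyl-4-[(triethylsilyl)oxy]pent-2-en-1-yl}-1,2-dimethylcyclopentyl]-6-{2-methoxy-3-methyl-5-[(triisopropylsilyl)oxy]phenyl}-4-methylhex-4-en-2-one | COc1c(C)cc(O[Si](C(C)C)(C(C)C)C(C)C)cc1C/C=C(\C)CC(=O)C[C@@]1(C)CCC[C@@]1(C)C(O)/C=C/C(C)(C)O[Si](CC)(CC)CC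
F14 | step 21 | {3-[(2E)-4-chloro-3-methylbut-2-en-1-yl]-4-methoxy-5-methylphenoxy}triisopropylsilane | ClC/C(C)=C/Cc1cc(O[Si](C(C)C)(C(C)C)C(C)C)cc(C)c1OC
F15 | step 21 | allylbarium chloride from F14 | Cl[Ba]C/C(C)=C/Cc1cc(O[Si](C(C)C)(C(C)C)C(C)C)cc(C)c1OC
F16 | step 21 | (2E)-1-[(1R,2R)-2-[(4E)-2-hydroxy-6-{2-methoxy-3-methyl-5-[(triisopropylsilyl)oxy]phenyl}-4-methylhex-4-en-1-yl]-1,2-dimethylcyclopentyl]-4-methyl-4-[(triethylsilyl)oxy]pent-2-en-1-one | COc1c(C)cc(O[Si](C(C)C)(C(C)C)C(C)C)cc1C/C=C(\C)CC(O)C[C@@]1(C)CCC[C@@]1(C)C(=O)/C=C/C(C)(C)O[Si](CC)(CC)CC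
F17 | step 22 | (2E)-1-[(1R,2R)-2-[(4E)-3-(benzenesulfonyl)-6-(5-hydroxy-2-methoxy-3-methylphenyl)-4-methyl-2-oxohex-4-en-1-yl]-1,2-dimethylcyclopentyl]-4-hydroxy-4-methylpent-2-en-1-one | COc1c(C)cc(O)cc1C/C=C(\C)C(S(=O)(=O)c1ccccc1)C(=O)C[C@@]1(C)CCC[C@@]1(C)C(=O)/C=C/C(C)(C)O
A1 | alternative 1 | 2-tert-butyl-6-methyl-1,3-dioxin-4-one (single enantiomer; acetal stereocentre left unspecified in the SMILES of A1 and A3) | CC1=CC(=O)OC(C(C)(C)C)O1
A2 | alternative 1 | 1,2-dimethylcyclopentene | CC1=C(C)CCC1
A3 | alternative 1 | cis-anti-cis photoadduct (tricyclic acetal lactone) | CC(C)(C)C1OC(=O)[C@H]2[C@@](C)(O1)[C@]3(C)CCC[C@]23C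
A4 | alternative 1 | 2-[(1R,2R)-2-acetyl-1,2-dimethylcyclopentyl]acetic acid | OC(=O)C[C@@]1(C)CCC[C@@]1(C)C(C)=O
A5 | alternative 2 | cis-1,5-dimethylbicyclo[3.2.0]hept-6-ene (meso) | C[C@]12CCC[C@@]1(C)C=C2
A6 | alternative 2 | butyl vinyl ether | CCCCOC=C
A7 | alternative 2 | cis-1-[(Z)-2-butoxyethenyl]-2-ethenyl-1,2-dimethylcyclopentane (single enantiomer) | CCCCO/C=C\[C@@]1(C)CCC[C@@]1(C)C=C
A8 | alternative 3 | 2-methylhept-1-en-6-yne | C#CCCCC(C)=C
A9 | alternative 3 | (R)-5-methylbicyclo[3.3.0]oct-1-en-3-one | O=C1C[C@@]2(C)CCCC2=C1
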